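**Strategy.** The upper pyran ring (O1–C2–C3–C4–C4a–C8a) is cut at C3–C4 and O1–C2. C4 is a diarylmethine on ring A ortho to O1, hence the methide carbon of an o-quinone methide; C3 carries an aryl group next to the C2–O1 unit, hence the α-carbon of an arylacetaldehyde. One enamine-catalysed formal [4+2] annulation joins the two halves, closes the pyran as a lactol and sets C3 and C4 trans. Its precursor is the o-hydroxybenzhydrol 20, a 4-benzyloxy-2-hydroxyphenyl carbinol on the benzylated (3S)-lower isoflavan, which is built by Evans alkylation and Mitsunobu closure; the partner is aldehyde 24.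

Key step: step 15

Remark on the chemistry: carbinol 20 is carried as both carbinol epimers and lactol 26 as both C2 anomers; these centres are erased in steps 15 and 16.

**Route**

Step 1
Reactants: 1 2,4-dihydroxybenzaldehyde
Product: 2 4-(benzyloxy)-2-hydroxybenzaldehyde
Conditions: BnBr (1.05 equiv), NaHCO3, MeCN, 80 °C
Reagents that add atoms: benzyl bromide, BrCc1ccccc1
Why: Williamson etherification; the 2-OH is hydrogen-bonded to the formyl group, so the weak base alkylates only the 4-OH.

Step 2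
Reactants: 2 4-(benzyloxy)-2-hydroxybenzaldehyde
Product: 3 4-(benzyloxy)-2-[(triisopropylsilyl)oxy]benzaldehyde
Conditions: TIPSCl, imidazole, DMF, rt
Reagents that add atoms: triisopropylsilyl chloride, CC(C)[Si](Cl)(C(C)C)C(C)C
Why: Imidazole-promoted silylation of the phenol; the bulky aryl silyl ether resists hydride, enolate and O-to-O migration, cannot assist ionisation of the later benzylic bromide, and is removed by fluoride beside benzyl ethers and the aryl bromide.

Step 3
Reactants: 3 4-(benzyloxy)-2-[(triisopropylsilyl)oxy]benzaldehyde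
Product: 4 {4-(benzyloxy)-2-[(triisopropylsilyl)oxy]phenyl}methanol
Conditions: NaBH4, THF/MeOH, 0 °C
Reagents that add atoms: none
Why: Borohydride reduction of an aryl aldehyde to the benzylic alcohol; nothing else in the molecule is reducible.

Step 4
Reactants: 4 {4-(benzyloxy)-2-[(triisopropylsilyl)oxy]phenyl}methanol
Product: 5 4-(benzyloxy)-2-[(triisopropylsilyl)oxy]benzyl bromide
Conditions: PBr3 (0.4 equiv), Et2O, 0 °C; crude bromide used at once
Reagents that add atoms: phosphorus tribromide, BrP(Br)Br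
Why: Conversion of a benzylic alcohol into the bromide through its phosphite ester; the electron-rich bromide is labile and is therefore not purified or stored.

Step 5
Reactants: 6 5-bromo-2-hydroxy-4-methoxybenzaldehyde
Product: 7 2-(benzyloxy)-5-bromo-4-methoxybenzaldehyde
Conditions: BnBr, K2CO3, DMF, rt to 50 °C
Reagents that add atoms: benzyl bromide, BrCc1ccccc1
Why: Williamson etherification of the only phenol.

Step 6
Reactants: 7 2-(benzyloxy)-5-bromo-4-methoxybenzaldehyde
Product: 9 2-[2-(benzyloxy)-5-bromo-4-methoxyphenyl]acetaldehyde, via enol ether 8 (not isolated)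
Conditions: MeOCH2PPh3Cl, KOtBu, THF, 0 °C to rt; then 2 M HCl, THF, 50 °C
Reagents that add atoms: (methoxymethyl)triphenylphosphonium chloride, [Cl-].COC[P+](c1ccccc1)(c1ccccc1)c1ccccc1; water, O
Why: Wittig methoxymethylenation followed by acid hydrolysis of the enol ether is the standard one-carbon homologation of an aryl aldehyde; the aryl bromide and benzyl ether are inert to both stages.

Step 7
Reactants: 9 2-[2-(benzyloxy)-5-bromo-4-methoxyphenyl]acetaldehyde
Product: 10 2-[2-(benzyloxy)-5-bromo-4-methoxyphenyl]acetic acid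
Conditions: NaClO2, NaH2PO4, 2-methyl-2-butene, t-BuOH/THF/H2O, 0 °C to rt
Reagents that add atoms: sodium chlorite, [Na+].[O-]Cl=O
Why: Pinnick oxidation of the aldehyde; the alkene scavenger removes hypochlorous acid before it can chlorinate the electron-rich ring.

Step 8
Reactants: 10 2-[2-(benzyloxy)-5-bromo-4-methoxyphenyl]acetic acid
Product: 12 (4S)-4-benzyl-3-{2-[2-(benzyloxy)-5-bromo-4-methoxyphenyl]acetyl}oxazolidin-2-one, via mixed pivalic anhydride 11 (not isolated)
Conditions: PivCl, Et3N, THF, −20 °C; then (S)-4-benzyloxazolidin-2-one, LiCl, −20 °C to rt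
Reagents that add atoms: (S)-4-benzyloxazolidin-2-one, O=C1N[C@@H](Cc2ccccc2)CO1
Why: N-acylation of the Evans auxiliary through the mixed anhydride; the hindered pivaloyl carbonyl directs attack to the arylacetyl carbonyl.

Step 9
Reactants: 12 (4S)-4-benzyl-3-{2-[2-(benzyloxy)-5-bromo-4-methoxyphenyl]acetyl}oxazolidin-2-one; 5 4-(benzyloxy)-2-[(triisopropylsilyl)oxy]benzyl bromide
Product: 14 (4S)-4-benzyl-3-[(2S)-2-[2-(benzyloxy)-5-bromo-4-methoxyphenyl]-3-{4-(benzyloxy)-2-[(triisopropylsilyl)oxy]phenyl}propanoyl]oxazolidin-2-one, via sodium enolate 13 (not isolated)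
Conditions: NaHMDS (1.05 equiv), THF, −78 °C; then 5, −78 to −40 °C
Reagents that add atoms: none
Why: Evans asymmetric alkylation; the chelated Z-enolate is shielded on one face by the C4 benzyl group of the (4S)-auxiliary, so the benzylic bromide enters from the other face and sets the new centre S (the future lower C3).

Step 10
Reactants: 14 (4S)-4-benzyl-3-[(2S)-2-[2-(benzyloxy)-5-bromo-4-methoxyphenyl]-3-{4-(benzyloxy)-2-[(triisopropylsilyl)oxy]phenyl}propanoyl]oxazolidin-2-one
Product: 16 (2S)-2-[2-(benzyloxy)-5-bromo-4-methoxyphenyl]-3-[4-(benzyloxy)-2-hydroxyphenyl]propan-1-ol, via silyl ether alcohol 15 (not isolated)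
Conditions: LiBH4, MeOH (1.2 equiv), THF, 0 °C; aq. NH4Cl; then TBAF on the crude alcohol, THF, 0 °C
Reagents that add atoms: none
Why: Reductive cleavage of the imide with LiBH4 removes the auxiliary without touching the aryl bromide or the α-centre, and fluoride desilylation then frees the phenol needed for ring closure.

Step 11
Reactants: 16 (2S)-2-[2-(benzyloxy)-5-bromo-4-methoxyphenyl]-3-[4-(benzyloxy)-2-hydroxyphenyl]propan-1-ol
Product: 17 (3S)-7-(benzyloxy)-3-[2-(benzyloxy)-5-bromo-4-methoxyphenyl]chroman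
Conditions: PPh3, DIAD, THF, 0 °C to rt
Reagents that add atoms: none
Why: Intramolecular Mitsunobu etherification; the phenol displaces the activated primary alcohol (6-exo-tet) to close the lower pyran, and the stereocentre is not at the reacting carbon, so it stays S.

Step 12
Reactants: 17 (3S)-7-(benzyloxy)-3-[2-(benzyloxy)-5-bromo-4-methoxyphenyl]chroman; 2 4-(benzyloxy)-2-hydroxybenzaldehyde
Product: 20 5-(benzyloxy)-2-[{4-(benzyloxy)-5-[(3S)-7-(benzyloxy)chroman-3-yl]-2-methoxyphenyl}(hydroxy)methyl]phenol (both carbinol epimers), via aryllithium 18 (not isolated), via sodium phenolate 19 (not isolated)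
Conditions: 2 (1.5 equiv), NaH, THF, 0 °C; 17, n-BuLi, THF, −78 °C; combine, −78 to 0 °C; aq. NH4Cl; Et3N-deactivated silica
Reagents that add atoms: none
Why: Bromine–lithium exchange followed by 1,2-addition to the aldehyde, whose phenol is masked as its sodium salt, gives the free o-hydroxybenzhydrol directly, so no protecting group has to be removed from this acid-labile carbinol; benzyl ethers survive butyllithium at −78 °C.

Step 13
Reactants: 21 2-hydroxy-4-methoxybenzaldehyde
Product: 22 2-(benzyloxy)-4-methoxybenzaldehyde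
Conditions: BnBr, K2CO3, DMF, rt to 50 °C
Reagents that add atoms: benzyl bromide, BrCc1ccccc1
Why: Williamson etherification of the only phenol.

Step 14
Reactants: 22 2-(benzyloxy)-4-methoxybenzaldehyde
Product: 24 2-[2-(benzyloxy)-4-methoxyphenyl]acetaldehyde, via enol ether 23 (not isolated)
Conditions: MeOCH2PPh3Cl, KOtBu, THF, 0 °C to rt; then 2 M HCl, THF, 50 °C; used fresh
Reagents that add atoms: (methoxymethyl)triphenylphosphonium chloride, [Cl-].COC[P+](c1ccccc1)(c1ccccc1)c1ccccc1; water, O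
Why: Wittig methoxymethylenation and enol ether hydrolysis, the same one-carbon homologation as in step 6; the aldehyde is used at once because arylacetaldehydes self-condense.

Step 15
Reactants: 20 5-(benzyloxy)-2-[{4-(benzyloxy)-5-[(3S)-7-(benzyloxy)chroman-3-yl]-2-methoxyphenyl}(hydroxy)methyl]phenol; 24 2-[2-(benzyloxy)-4-methoxyphenyl]acetaldehyde
Product: 26 (3S,4R)-7-(benzyloxy)-4-{4-(benzyloxy)-5-[(3S)-7-(benzyloxy)chroman-3-yl]-2-methoxyphenyl}-3-[2-(benzyloxy)-4-methoxyphenyl]chroman-2-ol (C2 anomers), via o-quinone methide 25 (not isolated)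
Conditions: (S)-α,α-diphenylprolinol trimethylsilyl ether (20 mol %), PhCO2H (20 mol %), 24 (2 equiv), CH2Cl2, rt
Reagents that add atoms: none
Why: Benzoic acid promotes loss of water from 20 to the (E)-o-quinone methide 25, which the benzyloxy group para to the methide carbon and the dialkoxyaryl substituent stabilise enough to form under conditions that leave the silyl ether catalyst and the enamine intact; the E-enamine of 24 attacks the methide carbon through its β-carbon (C3–C4), and the freed phenoxide adds to the iminium carbon (O1–C2, 6-exo-trig) before hydrolysis to the lactol. This is the established secondary-amine-catalysed formal [4+2] annulation of in situ o-quinone methides with aldehydes, a Michael addition/hemiacetalisation cascade. C3 is set by the catalyst: the CPh2OTMS group blocks one enamine face as in its Michael additions to nitroalkenes, which for the (S)-catalyst should translate into 3S. C4 follows from the open, anti approach of the E-methide to that enamine face, giving 4R and the trans C3/C4 pair; this is also the thermodynamic lactol, since C3 can epimerise through the open aldehyde and C4 cannot. The step needs C-attack over N-attack on 25 and catalyst control of the C4 face: amine addition to 25 is reversible, and the resident (3S) centre lies beyond the central arene, too far to bias the methide faces. The anomeric centre is left uncontrolled because step 16 removes it.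

Step 16
Reactants: 26 (3S,4R)-7-(benzyloxy)-4-{4-(benzyloxy)-5-[(3S)-7-(benzyloxy)chroman-3-yl]-2-methoxyphenyl}-3-[2-(benzyloxy)-4-methoxyphenyl]chroman-2-ol
Product: 27 (3S,4R)-7-(benzyloxy)-4-{4-(benzyloxy)-5-[(3S)-7-(benzyloxy)chroman-3-yl]-2-methoxyphenyl}-3-[2-(benzyloxy)-4-methoxyphenyl]chroman
Conditions: Et3SiH (3 equiv), BF3·OEt2 (1.5 equiv), CH2Cl2, −78 to −30 °C
Reagents that add atoms: none
Why: Ionic hydrogenation of a lactol; BF3 ionises C2–OH to the cyclic oxocarbenium ion, which the silane reduces at low temperature, while C3, C4 and the benzyl ethers are not involved.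

Step 17
Reactants: 27 (3S,4R)-7-(benzyloxy)-4-{4-(benzyloxy)-5-[(3S)-7-(benzyloxy)chroman-3-yl]-2-methoxyphenyl}-3-[2-(benzyloxy)-4-methoxyphenyl]chroman
Product: 28 (3S,4R)-4-{4-hydroxy-5-[(3S)-7-hydroxychroman-3-yl]-2-methoxyphenyl}-3-(2-hydroxy-4-methoxyphenyl)chroman-7-ol
Conditions: H2 (1 atm), 10% Pd/C, THF/MeOH, rt
Reagents that add atoms: none
Why: Catalytic hydrogenolysis cleaves the four benzyl aryl ethers; the chroman C–O bonds are not benzylic, and the three stereocentres carry no exchangeable hydrogen under these conditions.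

**Compound list**

1 | 2,4-dihydroxybenzaldehyde | O=Cc1ccc(O)cc1O | starting material
2 | 4-(benzyloxy)-2-hydroxybenzaldehyde | O=Cc1ccc(OCc2ccccc2)cc1O | intermediate
3 | 4-(benzyloxy)-2-[(triisopropylsilyl)oxy]benzaldehyde | O=Cc1ccc(OCc2ccccc2)cc1O[Si](C(C)C)(C(C)C)C(C)C | intermediate
4 | {4-(benzyloxy)-2-[(triisopropylsilyl)oxy]phenyl}methanol | OCc1ccc(OCc2ccccc2)cc1O[Si](C(C)C)(C(C)C)C(C)C | intermediate
5 | 4-(benzyloxy)-2-[(triisopropylsilyl)oxy]benzyl bromide | BrCc1ccc(OCc2ccccc2)cc1O[Si](C(C)C)(C(C)C)C(C)C | intermediate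
6 | 5-bromo-2-hydroxy-4-methoxybenzaldehyde | COc1cc(O)c(C=O)cc1Br | starting material
7 | 2-(benzyloxy)-5-bromo-4-methoxybenzaldehyde | COc1cc(OCc2ccccc2)c(C=O)cc1Br | intermediate
8 | 1-(benzyloxy)-4-bromo-5-methoxy-2-(2-methoxyethenyl)benzene (E/Z enol ether, formed in the flask) | COC=Cc1cc(Br)c(OC)cc1OCc1ccccc1 | intermediate
9 | 2-[2-(benzyloxy)-5-bromo-4-methoxyphenyl]acetaldehyde | COc1cc(OCc2ccccc2)c(CC=O)cc1Br | intermediate
10 | 2-[2-(benzyloxy)-5-bromo-4-methoxyphenyl]acetic acid | COc1cc(OCc2ccccc2)c(CC(=O)O)cc1Br | intermediate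
11 | mixed anhydride of 10 with pivalic acid (formed in the flask) | CC(C)(C)C(=O)OC(=O)Cc1cc(Br)c(OC)cc1OCc1ccccc1 | intermediate
12 | (4S)-4-benzyl-3-{2-[2-(benzyloxy)-5-bromo-4-methoxyphenyl]acetyl}oxazolidin-2-one | COc1cc(OCc2ccccc2)c(CC(=O)N2[C@@H](Cc3ccccc3)COC2=O)cc1Br | intermediate
13 | sodium (Z)-enolate of 12 (formed in the flask) | [Na+].[O-]/C(=C\c1cc(Br)c(OC)cc1OCc1ccccc1)N1[C@@H](Cc2ccccc2)COC1=O | intermediate
14 | (4S)-4-benzyl-3-[(2S)-2-[2-(benzyloxy)-5-bromo-4-methoxyphenyl]-3-{4-(benzyloxy)-2-[(triisopropylsilyl)oxy]phenyl}propanoyl]oxazolidin-2-one | O=C([C@@H](Cc1ccc(OCc2ccccc2)cc1O[Si](C(C)C)(C(C)C)C(C)C)c1cc(Br)c(OC)cc1OCc1ccccc1)N1[C@@H](Cc2ccccc2)COC1=O | intermediate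
15 | (2S)-2-[2-(benzyloxy)-5-bromo-4-methoxyphenyl]-3-{4-(benzyloxy)-2-[(triisopropylsilyl)oxy]phenyl}propan-1-ol (crude, not purified) | OC[C@@H](Cc1ccc(OCc2ccccc2)cc1O[Si](C(C)C)(C(C)C)C(C)C)c1cc(Br)c(OC)cc1OCc1ccccc1 | intermediate
16 | (2S)-2-[2-(benzyloxy)-5-bromo-4-methoxyphenyl]-3-[4-(benzyloxy)-2-hydroxyphenyl]propan-1-ol | OC[C@@H](Cc1ccc(OCc2ccccc2)cc1O)c1cc(Br)c(OC)cc1OCc1ccccc1 | intermediate
17 | (3S)-7-(benzyloxy)-3-[2-(benzyloxy)-5-bromo-4-methoxyphenyl]chroman | COc1cc(OCc2ccccc2)c([C@H]2COc3cc(OCc4ccccc4)ccc3C2)cc1Br | intermediate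
18 | {4-(benzyloxy)-5-[(3S)-7-(benzyloxy)chroman-3-yl]-2-methoxyphenyl}lithium (formed in the flask) | [Li]c1cc([C@H]2COc3cc(OCc4ccccc4)ccc3C2)c(OCc2ccccc2)cc1OC | intermediate
19 | sodium 5-(benzyloxy)-2-formylphenolate (formed in the flask) | [Na+].[O-]c1cc(OCc2ccccc2)ccc1C=O | intermediate
20 | 5-(benzyloxy)-2-[{4-(benzyloxy)-5-[(3S)-7-(benzyloxy)chroman-3-yl]-2-methoxyphenyl}(hydroxy)methyl]phenol (both carbinol epimers) | OC(c1ccc(OCc2ccccc2)cc1O)c1cc([C@H]2COc3cc(OCc4ccccc4)ccc3C2)c(OCc2ccccc2)cc1OC | intermediate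
21 | 2-hydroxy-4-methoxybenzaldehyde | COc1ccc(C=O)c(O)c1 | starting material
22 | 2-(benzyloxy)-4-methoxybenzaldehyde | COc1ccc(C=O)c(OCc2ccccc2)c1 | intermediate
23 | 2-(benzyloxy)-4-methoxy-1-(2-methoxyethenyl)benzene (E/Z enol ether, formed in the flask) | COC=Cc1ccc(OC)cc1OCc1ccccc1 | intermediate
24 | 2-[2-(benzyloxy)-4-methoxyphenyl]acetaldehyde | O=CCc1ccc(OC)cc1OCc1ccccc1 | intermediate
25 | (E)-3-(benzyloxy)-6-({4-(benzyloxy)-5-[(3S)-7-(benzyloxy)chroman-3-yl]-2-methoxyphenyl}methylidene)cyclohexa-2,4-dien-1-one (o-quinone methide, formed in the flask) | COc1cc(OCc2ccccc2)c([C@H]2COc3cc(OCc4ccccc4)ccc3C2)cc1/C=C5\C=CC(OCc2ccccc2)=CC5=O | intermediate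
26 | (3S,4R)-7-(benzyloxy)-4-{4-(benzyloxy)-5-[(3S)-7-(benzyloxy)chroman-3-yl]-2-methoxyphenyl}-3-[2-(benzyloxy)-4-methoxyphenyl]chroman-2-ol (C2 anomers) | COc1ccc([C@H]2C(O)Oc3cc(OCc4ccccc4)ccc3[C@@H]2c2cc([C@H]5COc6cc(OCc7ccccc7)ccc6C5)c(OCc5ccccc5)cc2OC)c(OCc2ccccc2)c1 | intermediate
27 | (3S,4R)-7-(benzyloxy)-4-{4-(benzyloxy)-5-[(3S)-7-(benzyloxy)chroman-3-yl]-2-methoxyphenyl}-3-[2-(benzyloxy)-4-methoxyphenyl]chroman | COc1ccc([C@H]2COc3cc(OCc4ccccc4)ccc3[C@@H]2c2cc([C@H]5COc6cc(OCc7ccccc7)ccc6C5)c(OCc5ccccc5)cc2OC)c(OCc2ccccc2)c1 | intermediate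
28 | (3S,4R)-4-{4-hydroxy-5-[(3S)-7-hydroxychroman-3-yl]-2-methoxyphenyl}-3-(2-hydroxy-4-methoxyphenyl)chroman-7-ol | COc1ccc([C@H]2COc3cc(O)ccc3[C@@H]2c2cc([C@H]3COc4cc(O)ccc4C3)c(O)cc2OC)c(O)c1 | target

**Counts and risks**

Total step count: 17. Longest linear sequence: 11 steps (from 6 through steps 5–12 and 15–17).

Steps most likely to fail:

1. Step 15. The enamine of the ortho-substituted arylacetaldehyde may add too slowly, so that the quinone methide is lost to self-condensation or stays parked as its amine adduct, and control of the C4 face may be incomplete. The fallback sets out from 20 and 24 and returns at 26; it moves the activation from the nucleophile to the electrophile. Aldehyde 24 would be condensed with benzyl carbamate (TsOH cat., toluene, 4 Å sieves) to benzyl N-[(E)-2-(2-(benzyloxy)-4-methoxyphenyl)ethenyl]carbamate F1. A chiral BINOL-derived phosphoric acid (TRIP type, enantiomer chosen for the 4R series) would then dehydrate 20 and hold methide 25 and F1 in a hydrogen-bonded assembly for an inverse-electron-demand oxa-Diels–Alder reaction; endo addition of the E-alkene should give the trans-3,4-diaryl 2-(benzyloxycarbonylamino)chroman F2. Dilute aqueous acid in THF would hydrolyse the N,O-acetal of F2 to lactol 26.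

2. Step 16. Ionisation at C2 may be followed by loss of the acidic C3–H (to a 3-aryl-4H-chromene) and re-protonation, which would scramble C3. The fallback sets out from 26 and returns at 27 and avoids any cation at C2. NaBH4 (THF/MeOH, 0 °C) would reduce the open hydroxy-aldehyde tautomer of 26 to (2S,3R)-3-[4-(benzyloxy)-2-hydroxyphenyl]-3-{4-(benzyloxy)-5-[(3S)-7-(benzyloxy)chroman-3-yl]-2-methoxyphenyl}-2-[2-(benzyloxy)-4-methoxyphenyl]propan-1-ol F3. An intramolecular Mitsunobu etherification (PPh3, DIAD, THF), the closure already used for 17, would then form O1–C2 and give 27.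

3. Step 12. Aryllithium 18 may be protonated by incompletely deprotonated 2, or may add sluggishly to the sparingly soluble, deactivated phenolate 19; either returns debrominated isoflavan. The fallback sets out from 17 and returns at 20, using the silyl-protected aldehyde 3 already made in step 2. Aryllithium 18 would be added to 3 at −78 °C to give the O-silylated carbinol (3S)-7-(benzyloxy)-3-{2-(benzyloxy)-5-[{4-(benzyloxy)-2-[(triisopropylsilyl)oxy]phenyl}(hydroxy)methyl]-4-methoxyphenyl}chroman F4. TBAF in THF at 0 °C would unmask the phenol without acid and give 20.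

Further compounds
F1 | step 15 | benzyl N-[(E)-2-(2-(benzyloxy)-4-methoxyphenyl)ethenyl]carbamate | COc1ccc(/C=C/NC(=O)OCc2ccccc2)c(OCc2ccccc2)c1
F2 | step 15 | benzyl N-[(3S,4R)-7-(benzyloxy)-4-{4-(benzyloxy)-5-[(3S)-7-(benzyloxy)chroman-3-yl]-2-methoxyphenyl}-3-[2-(benzyloxy)-4-methoxyphenyl]chroman-2-yl]carbamate (C2 epimers) | COc1ccc([C@H]2C(NC(=O)OCc3ccccc3)Oc3cc(OCc4ccccc4)ccc3[C@@H]2c2cc([C@H]5COc6cc(OCc7ccccc7)ccc6C5)c(OCc5ccccc5)cc2OC)c(OCc2ccccc2)c1
F3 | step 16 | (2S,3R)-3-[4-(benzyloxy)-2-hydroxyphenyl]-3-{4-(benzyloxy)-5-[(3S)-7-(benzyloxy)chroman-3-yl]-2-methoxyphenyl}-2-[2-(benzyloxy)-4-methoxyphenyl]propan-1-ol | COc1ccc([C@@H](CO)[C@H](c2ccc(OCc3ccccc3)cc2O)c2cc([C@H]3COc4cc(OCc5ccccc5)ccc4C3)c(OCc3ccccc3)cc2OC)c(OCc2ccccc2)c1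
F4 | step 12 | (3S)-7-(benzyloxy)-3-{2-(benzyloxy)-5-[{4-(benzyloxy)-2-[(triisopropylsilyl)oxy]phenyl}(hydroxy)methyl]-4-methoxyphenyl}chroman (both carbinol epimers) | OC(c1ccc(OCc2ccccc2)cc1O[Si](C(C)C)(C(C)C)C(C)C)c1cc([C@H]2COc3cc(OCc4ccccc4)ccc3C2)c(OCc2ccccc2)cc1OC
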